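0.600 mM is what alder, the closed flask, is charged with of D beyond its L; I call this excess a = D − L. The earlier runs read as if L ties up D one for one, so I count turnovers per mM of a.

| flask | Z | E | D | L | remark | time |
|---|---|---|---|---|---|---|
| Saturday's | 0.20 M | 0.20 M | 1.6 mM | 1 mM | run made earlier |  |
| Tuesday's | 0.20 M | 0.20 M | 2.2 mM | 1 mM | run made earlier |  |
| Thursday's | 0.20 M | 0.20 M | 3.5 mM | 1 mM | run made earlier |  |
| ash | 0.20 M | 0.200 M | 1.6 mM | 1.0 mM | a single well-mixed tank run continuously and read at steady state, 20 min in it on average |  |
| birch | 0.20 M | 0.200 M (fed, over 20.0 min) | 1.6 mM | 1.0 mM | all but E at the start; E goes in evenly over 20.0 min, the run ends at 20 min | 20 min |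
| alder | 0.20 M | 0.200 M | 1.6 mM | 1.0 mM | everything together in a closed stirred flask, run for 20 min | 20 min |
| elm | 0.20 M (fed, over 20.0 min) | 0.200 M | 1.6 mM | 1.0 mM | a stirred flask in which Z is dosed at a steady rate over 20.0 min without added volume, worked up at 20 min | 20 min |

| Saturday's: time / min | Saturday's: Q / % | Tuesday's: time / min | Tuesday's: Q / % | Thursday's: time / min | Thursday's: Q / % |
|---|---|---|---|---|---|
| 2.50 | 1 | 2.00 | 0 | 2.00 | 0 |
| 5.00 | 0 | 4.00 | 5 | 4.00 | 15 |
| 8.00 | 8 | 6.00 | 5 | 6.00 | 18 |
| 10.0 | 7 | 12.0 | 18 | 12.0 | 31 |
| 12.0 | 7 | 25.0 | 34 | 25.0 | 49 |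

(scatter of a reading: 2 percentage points)

1. the set-up with the highest amount of Q at the outlet or at the end, in percent of the Z put in ("none" if the first two lie within 2 percentage points) (ash / birch / alder / elm / none)
2. amount of Q at the outlet or at the end, in percent of the Z put in, ash
3. amount of Q at the outlet or at the end, in percent of the Z put in, birch
4. amount of Q at the outlet or at the end, in percent of the Z put in, alder
5. amount of Q at the outlet or at the end, in percent of the Z put in, elm

- the stated concentrations are those of everything mixed, before any reaction; amounts are the same in each set-up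
- what was read earlier has a scatter of 2 percentage points, one standard deviation
- the feed brings no volume worth counting
- the earlier runs were made in a closed, stirred flask

A turnover here is one mM of Q made per mM of a. Tuesday's last reading, 34% of Z at 25.0 min with a at 1.20 mM, counts 56.7 turnovers. That is 2.27 min⁻¹, my turnover frequency n: mM of Q made per mM of a per minute. As a check, Saturday's run has alder's D and L, and n gives it 8.16% at 12.0 min, against 7% read, with a scatter of 2 percentage points.

So alder should count N = n t = 45.3 turnovers in 20 min, which makes 27.2 mM of Q, or 13.6% of Z. Saturday's, Tuesday's and Thursday's runs share Z at 0.20 M and E at 0.20 M, so I assume the rate is proportional to each. Birch and elm dose one of them evenly, which averages 0.5 of its charge, so I reckon 6.80% for each. Ash works at outlet strength, so one pass of correction gives it 10.2%. I therefore back alder, ahead of ash by 3.4 points, which is more than the margin.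

The forecast gives ash 13%, birch 8%, alder 14.6% and elm 8%, and names none as best: “The top two lie within 2 points, though only narrowly.” There it parts from my call of alder.

The flask gives ash 13.0%, birch 10.0%, alder 16.0% and elm 7.78%, so the best is alder, clear of ash by 3.0 points.

    D + L ⇌ J, settled at all times (K = 2500 M⁻¹)
    Z + G → X (k = 0.290 M⁻¹ min⁻¹)
    E + D + G → D + Q (k = 170 M⁻² min⁻¹)
    Z + D ⇌ D + G (K = 1.90, k = 98.0 M⁻¹ min⁻¹)

Alder ends with D at 56.6% of the catalyst charged, which is 0.906 mM, more than the a I counted on. Its Q comes to 53.2 turnovers per mM of a, more than my N.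

A neighbouring flask is alder with E at 0.050 M. Scaling N with E gives 11.3 turnovers, or 3.40% of Z. That neighbouring flask gives 4.45%.

The readings stem from a simulated flask on assumed constants; noise was put on by code.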